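**Retrosynthetic overview**

1. Numbering: ring O1–O2–C3(OH)(CH2CO2H)–C4(Me)–C5–C6(Me), side chain C1'–C10'. The acid and the C3 hemiketal are released last from a methyl ester and a C3 methyl peroxyketal; C3–OH settles axial (anomeric effect).
2. C6–CH3 is cut next: axial C-methylation of the C6 peroxycarbenium ion of a 3,6-dimethoxy-1,2-dioxane, steered by the equatorial C4 methyl group. The side chain must therefore already sit on C6.
3. The only ring, the 1,2-dioxane O1–O2–C3–C4–C5–C6, closes by double peroxyketalisation of an open-chain 1,4-diketone (C3=O, C6=O) with H2O2.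
4. C6–C1' is made by Weinreb ketone synthesis from the side-chain Grignard reagent and a C6 N-methoxy-N-methylamide. The enabling feature: C6, the ring carbon on O1, stands 1,4 to the hemiketal carbon C3 and is a plain ketone carbonyl in the ring-opened 1,4-dicarbonyl form.
5. Bought stereocentres: C2' from (S)-1-bromo-3-chloro-2-methylpropane; C4 from (R)-2-methylsuccinic acid 4-methyl ester, whose four backbone carbons become C3–C6. C6 and C3 are relayed from C4.

Key step: step 4

Remark: compounds 1, 2, 5 and 6 are taken as purchasable; magnesium carboxylates and enolates formed in situ are treated as their parent compounds and not numbered separately.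

**Route**

Step 1
Reactants: 1 (7-bromoheptyl)benzene; 2 (S)-1-bromo-3-chloro-2-methylpropane
Product: 4 (R)-1-chloro-2-methyl-10-phenyldecane, via (7-phenylheptyl)magnesium bromide 3 (not isolated)
Conditions: 1, Mg, THF, 40 °C; then 2, Li2CuCl4 (3 mol %), THF, −20 °C → rt
Reagents that add atoms: none
Why: Kochi-type copper-catalysed sp3–sp3 Grignard cross-coupling should take place at the C–Br bond only (C–Cl is inert under Li2CuCl4 catalysis), and the purchased stereocentre is not touched, so C2' is fixed here (the descriptor changes from S to R only through the priority switch).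

Step 2
Reactants: 5 (R)-2-methylsuccinic acid 4-methyl ester; 6 monomethyl malonate
Product: 8 dimethyl (3R)-3-methyl-4-oxohexanedioate, via acyl imidazolide 7 (not isolated)
Conditions: 5, CDI, THF, rt; then 6, MgCl2, Et3N, MeCN, rt; aq. citric acid
Reagents that add atoms: none
Why: Masamune–Brooks C-acylation of the magnesium enolate of the malonate half-ester by the acyl imidazolide, followed by decarboxylation, should give the β-keto ester under near-neutral conditions that leave the C4 stereocentre intact.

Step 3
Reactants: 8 dimethyl (3R)-3-methyl-4-oxohexanedioate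
Product: 9 methyl (4R)-6-[methoxy(methyl)amino]-4-methyl-3,6-dioxohexanoate
Conditions: MeNH(OMe)·HCl, i-PrMgCl, THF, −20 → 0 °C; cold 1 M HCl
Reagents that add atoms: N,O-dimethylhydroxylamine hydrochloride, CNOC.Cl
Why: Aminolysis of an ester by the chloromagnesium amide (Weinreb amide synthesis) should take only the isolated C6 methyl ester, because the first equivalent of base turns the β-keto ester into a chelated magnesium enolate whose carbonyl groups are unreactive and whose C4–H is not acidic.

Step 4
Reactants: 4 (R)-1-chloro-2-methyl-10-phenyldecane; 9 methyl (4R)-6-[methoxy(methyl)amino]-4-methyl-3,6-dioxohexanoate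
Product: 11 methyl (4R,8R)-4,8-dimethyl-3,6-dioxo-16-phenylhexadecanoate, via Grignard reagent 10 (not isolated)
Conditions: 4, Mg (I2 cat.), THF, 60 °C; 9, i-PrMgCl (1.0 equiv), THF, −20 °C; then the solution of 10, −20 → 0 °C; cold 1 M HCl
Reagents that add atoms: none
Why: Weinreb–Nahm ketone synthesis: the primary Grignard reagent 10 adds to the amide carbonyl C6 of 9 (whose β-keto ester has first been converted by i-PrMgCl into its chelated magnesium enolate) to give the five-membered N,O-chelated magnesium hemiaminal, which collapses to the ketone only on acidic work-up, so the C6–C1' bond is formed once and no tertiary alcohol can arise. The closest precedent is the standard addition of alkylmagnesium halides to N-methoxy-N-methylamides in the presence of 1,3-dicarbonyl groups protected in situ as enolates. The step closes no ring and creates no stereocentre; C2' (β to magnesium) and C4 (flanked by the enolate carbon C3 and the C5 methylene) are not acidic under these conditions and are carried through unchanged. The selectivity needed is chemoselectivity for the amide over the C3 ketone and the ester, which the enolate secures, and mono-addition, which the chelate secures. The product holds every carbon of the target except the C6 methyl group, with C3 and C6 as the two carbonyls of a 1,4-diketone, so that step 5 can close the 1,2-dioxane and step 6 can set C6 by axial methylation with the side chain already in place.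

Step 5
Reactants: 11 methyl (4R,8R)-4,8-dimethyl-3,6-dioxo-16-phenylhexadecanoate
Product: 12 methyl 2-[(3S,4R,6S)-3,6-dimethoxy-4-methyl-6-[(2R)-2-methyl-10-phenyldecyl]-1,2-dioxan-3-yl]acetate
Conditions: H2O2 (anhydrous, Et2O solution, 1.2 equiv), HC(OMe)3, MeOH, CSA (cat.), 0 °C → rt
Reagents that add atoms: hydrogen peroxide, OO; trimethyl orthoformate, COC(OC)OC
Why: Acid-catalysed peroxyketalisation (the reaction type of cyclic peroxide formation from 1,4- and 1,5-diketones with H2O2 and of ketal–hydroperoxide exchange) should form the C6 methoxy hydroperoxide and add its OOH to the C3 carbonyl (6-exo-trig), and reversible ionisation at both ketal carbons should settle the chair with both OMe groups axial (anomeric effect) and C4-Me, the side chain and CH2CO2Me equatorial.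

Step 6
Reactants: 12 methyl 2-[(3S,4R,6S)-3,6-dimethoxy-4-methyl-6-[(2R)-2-methyl-10-phenyldecyl]-1,2-dioxan-3-yl]acetate
Product: 13 methyl 2-[(3S,4R,6S)-3-methoxy-4,6-dimethyl-6-[(2R)-2-methyl-10-phenyldecyl]-1,2-dioxan-3-yl]acetate
Conditions: AlMe3 (2.5 equiv), CH2Cl2, −78 → −40 °C; aq. Rochelle salt
Reagents that add atoms: trimethylaluminium, C[Al](C)C
Why: Proposed new method: AlMe3 should coordinate and ionise the C6 methoxy group (C6 carries two alkyl groups, whereas C3 is deactivated by the β-ester) to give the cyclic peroxycarbenium ion O1=C6+, and methyl transfer from the methoxy(trimethyl)aluminate should follow the axial trajectory on the half-chair with C4-Me pseudoequatorial and C3-OMe pseudoaxial, anti to C3-OMe and trans to C4-Me, so that the new methyl group ends axial and the side chain equatorial (6S); the closest known reactions are the Lewis-acid-mediated C–C bond formations of cyclic peroxyketals with allylsilanes and silyl enol ethers through peroxycarbenium ions, and the axial C-methylation of cyclic ketals through oxocarbenium ions with AlMe3.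

Step 7
Reactants: 13 methyl 2-[(3S,4R,6S)-3-methoxy-4,6-dimethyl-6-[(2R)-2-methyl-10-phenyldecyl]-1,2-dioxan-3-yl]acetate
Product: 15 2-[(3S,4R,6S)-3-hydroxy-4,6-dimethyl-6-[(2R)-2-methyl-10-phenyldecyl]-1,2-dioxan-3-yl]acetic acid, via ketal acid 14 (not isolated)
Conditions: LiOH, THF–H2O, 0 °C → rt; then 1 M HCl to pH 1, THF–H2O, rt
Reagents that add atoms: lithium hydroxide, [Li+].[OH-]; water, O
Why: Saponification is done while C3 is still a ketal (no free β-keto ester, no ring opening, and no α-hydrogen on either peroxy carbon for base-induced fragmentation), and the following specific-acid hydrolysis through the C3 peroxycarbenium ion should re-add water under thermodynamic control to put OH axial and cis to C4-Me (3S).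

**Compound list**

1 | (7-bromoheptyl)benzene | BrCCCCCCCc1ccccc1 | starting material
2 | (S)-1-bromo-3-chloro-2-methylpropane | C[C@H](CBr)CCl | starting material
3 | (7-phenylheptyl)magnesium bromide | Br[Mg]CCCCCCCc1ccccc1 | intermediate
4 | (R)-1-chloro-2-methyl-10-phenyldecane | C[C@H](CCCCCCCCc1ccccc1)CCl | intermediate
5 | (R)-2-methylsuccinic acid 4-methyl ester, (2R)-4-methoxy-2-methyl-4-oxobutanoic acid | COC(=O)C[C@@H](C)C(=O)O | starting material
6 | monomethyl malonate, 3-methoxy-3-oxopropanoic acid | COC(=O)CC(=O)O | starting material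
7 | methyl (3R)-4-(imidazol-1-yl)-3-methyl-4-oxobutanoate (acyl imidazolide) | COC(=O)C[C@@H](C)C(=O)n1ccnc1 | intermediate
8 | dimethyl (3R)-3-methyl-4-oxohexanedioate | COC(=O)C[C@@H](C)C(=O)CC(=O)OC | intermediate
9 | methyl (4R)-6-[methoxy(methyl)amino]-4-methyl-3,6-dioxohexanoate | CON(C)C(=O)C[C@@H](C)C(=O)CC(=O)OC | intermediate
10 | [(2R)-2-methyl-10-phenyldecyl]magnesium chloride | C[C@H](CCCCCCCCc1ccccc1)C[Mg]Cl | intermediate
11 | methyl (4R,8R)-4,8-dimethyl-3,6-dioxo-16-phenylhexadecanoate | C[C@H](CCCCCCCCc1ccccc1)CC(=O)C[C@@H](C)C(=O)CC(=O)OC | intermediate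
12 | methyl 2-[(3S,4R,6S)-3,6-dimethoxy-4-methyl-6-[(2R)-2-methyl-10-phenyldecyl]-1,2-dioxan-3-yl]acetate | C[C@H](CCCCCCCCc1ccccc1)C[C@@]1(OC)C[C@@H](C)[C@](OC)(CC(=O)OC)OO1 | intermediate
13 | methyl 2-[(3S,4R,6S)-3-methoxy-4,6-dimethyl-6-[(2R)-2-methyl-10-phenyldecyl]-1,2-dioxan-3-yl]acetate | C[C@H](CCCCCCCCc1ccccc1)C[C@@]1(C)C[C@@H](C)[C@](OC)(CC(=O)OC)OO1 | intermediate
14 | 2-[(3S,4R,6S)-3-methoxy-4,6-dimethyl-6-[(2R)-2-methyl-10-phenyldecyl]-1,2-dioxan-3-yl]acetic acid | C[C@H](CCCCCCCCc1ccccc1)C[C@@]1(C)C[C@@H](C)[C@](OC)(CC(=O)O)OO1 | intermediate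
15 | 2-[(3S,4R,6S)-3-hydroxy-4,6-dimethyl-6-[(2R)-2-methyl-10-phenyldecyl]-1,2-dioxan-3-yl]acetic acid | C[C@H](CCCCCCCCc1ccccc1)C[C@@]1(C)C[C@@H](C)[C@](O)(CC(=O)O)OO1 | target

**Step count and risks**

Total steps: 7. Longest linear sequence: 6 steps (5 → 8 → 9 → 11 → 12 → 13 → 15).

Steps most likely to fail:

Step 6 (labelled step). What may go wrong: Lewis-acid-induced heterolysis of the O–O bond (Criegee/Hock-type fragmentation), reduction of the peroxide by Al–C bonds, ionisation at C3 instead of C6, or loss of the axial preference. The fallback uses known chemistry, sets out from 11 and comes back at 13. Wittig methylenation of the C6 ketone (Ph3P=CH2 in excess, the β-keto ester being protected as its enolate) gives methyl (4R,8R)-4,8-dimethyl-6-methylidene-3-oxo-16-phenylhexadecanoate F1. Mukaiyama–Isayama silylperoxidation (Co(thd)2 cat., O2, Et3SiH) should give the tertiary silyl peroxide methyl (4R,8R)-4,6,8-trimethyl-3-oxo-16-phenyl-6-(triethylsilylperoxy)hexadecanoate F2 as both C6 epimers. HF·pyridine frees the hydroperoxide, which closes onto the C3 ketone; the (6S) hemiketal methyl 2-[(3S,4R,6S)-3-hydroxy-4,6-dimethyl-6-[(2R)-2-methyl-10-phenyldecyl]-1,2-dioxan-3-yl]acetate F3 is separated from its C6 epimer and ketalised (MeOH, HC(OMe)3, PPTS) to 13. This fallback gives up stereocontrol at C6 and relies on separation.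

Step 5. What may go wrong: acid-catalysed cyclodehydration of the 1,4-diketone to a furan, enolisation towards C4 with loss of configuration, or partition to a bridged ozonide or a 2-hydroperoxytetrahydrofuran instead of the monocyclic bis-peroxyketal. The fallback sets out from 11 and comes back at 12. Wittig methoxymethylenation (Ph3P=CHOMe in excess) gives the enol ether methyl (4R,8R)-6-(methoxymethylidene)-4,8-dimethyl-3-oxo-16-phenylhexadecanoate F4. Ozonolysis in MeOH–CH2Cl2 at −78 °C places the carbonyl oxide on C6 (the enol ether carbon leaves as methyl formate); methanol traps it as the methoxy hydroperoxide, which adds to the C3 ketone to give methyl 2-[(3S,4R,6S)-3-hydroxy-6-methoxy-4-methyl-6-[(2R)-2-methyl-10-phenyldecyl]-1,2-dioxan-3-yl]acetate F5. Mild ketalisation (MeOH, HC(OMe)3, PPTS) converts F5 into 12.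

Step 4. What may go wrong: incomplete enolate formation, so that the Grignard reagent is quenched by the β-keto ester or adds to the C3 ketone, or sluggish Grignard formation from the β-branched chloride. The fallback reverses the order of the two C-acylations, sets out from 5 and comes back at 11. Amidation of 5 (MeNH(OMe)·HCl, i-PrMgCl) gives (2R)-4-[methoxy(methyl)amino]-2-methyl-4-oxobutanoic acid F6. Its magnesium carboxylate is treated with 10 to give the keto acid (2R,6R)-2,6-dimethyl-4-oxo-14-phenyltetradecanoic acid F7. Masamune–Brooks homologation of F7 (CDI; 6, MgCl2, Et3N) then gives 11.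

Further compounds
F1 | step 6 | methyl (4R,8R)-4,8-dimethyl-6-methylidene-3-oxo-16-phenylhexadecanoate | C[C@H](CCCCCCCCc1ccccc1)CC(=C)C[C@@H](C)C(=O)CC(=O)OC
F2 | step 6 | methyl (4R,8R)-4,6,8-trimethyl-3-oxo-16-phenyl-6-(triethylsilylperoxy)hexadecanoate (both C6 epimers) | C[C@H](CCCCCCCCc1ccccc1)CC(C)(OO[Si](CC)(CC)CC)C[C@@H](C)C(=O)CC(=O)OC
F3 | step 6 | methyl 2-[(3S,4R,6S)-3-hydroxy-4,6-dimethyl-6-[(2R)-2-methyl-10-phenyldecyl]-1,2-dioxan-3-yl]acetate | C[C@H](CCCCCCCCc1ccccc1)C[C@@]1(C)C[C@@H](C)[C@](O)(CC(=O)OC)OO1
F4 | step 5 | methyl (4R,8R)-6-(methoxymethylidene)-4,8-dimethyl-3-oxo-16-phenylhexadecanoate (E/Z mixture) | C[C@H](CCCCCCCCc1ccccc1)CC(=COC)C[C@@H](C)C(=O)CC(=O)OC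
F5 | step 5 | methyl 2-[(3S,4R,6S)-3-hydroxy-6-methoxy-4-methyl-6-[(2R)-2-methyl-10-phenyldecyl]-1,2-dioxan-3-yl]acetate | C[C@H](CCCCCCCCc1ccccc1)C[C@@]1(OC)C[C@@H](C)[C@](O)(CC(=O)OC)OO1
F6 | step 4 | (2R)-4-[methoxy(methyl)amino]-2-methyl-4-oxobutanoic acid | CON(C)C(=O)C[C@@H](C)C(=O)O
F7 | step 4 | (2R,6R)-2,6-dimethyl-4-oxo-14-phenyltetradecanoic acid | C[C@H](CCCCCCCCc1ccccc1)CC(=O)C[C@@H](C)C(=O)O
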